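**Strategy.** Everything rests on cutting the C2–C3 bond of the butyl chain. A reagent-controlled boron aldol joins the (Z)-enolate of aryl ethyl ketone 1 to acetaldehyde 2 and, in one operation, makes that bond and both of its stereocentres. The step exploits the syn C2-methyl/C3-hydroxyl pair lying next to benzylic C1 on the 3,4,5-trimethoxyphenyl ring (ring A): C1 is kept as the ketone, which later lets the C3 hydroxyl direct a 1,3-anti reduction. The precursor is the achiral ketone as its diisopinocampheylboron (Z)-enolate. Reduction, silylation at O3, acylation at O1 with the 3,4-dimethoxybenzoyl (ring B) chloride and desilylation complete the route.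

Key step: step 1

Assumption: 3S calls for attack on the re face of acetaldehyde, and the (Z)-enolate bearing isopinocampheyl groups from (−)-α-pinene, (+)-Ipc2BOTf, is taken to deliver that face; the sense should be confirmed on the first batch of 5 by Mosher ester analysis, the antipodal reagent being equally accessible.

Step 1
Reactants: 1 1-(3,4,5-trimethoxyphenyl)propan-1-one; 2 acetaldehyde
Product: 5 (2R,3S)-3-hydroxy-2-methyl-1-(3,4,5-trimethoxyphenyl)butan-1-one, via (Z)-enol diisopinocampheylborinate 3 (not isolated), via boron aldolate 4 (not isolated)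
Conditions: (+)-Ipc2BOTf (diisopinocampheylboron triflate, 1.4 equiv, prepared beforehand from (+)-Ipc2BH and TfOH), iPr2NEt (2.5 equiv), CH2Cl2, −78 → 0 °C, 2 h; then 2 (4 equiv, freshly distilled), −78 → −20 °C, 16 h; then pH 7 buffer, MeOH, 30% H2O2, 0 °C → rt
Reagents that add atoms: none
Why: Ipc2BOTf and the hindered amine enolise ketone 1 on its only enolisable side to the (Z)-enol borinate 3; acetaldehyde then binds to boron and reacts through a closed six-membered chair (Zimmerman–Traxler) transition state with its methyl group equatorial, which turns the (Z) geometry into the 2,3-syn aldolate 4, and oxidative work-up releases 5. The closest known reaction type is the diisopinocampheylboron-mediated syn aldol of ethyl ketones with aldehydes (reagent-controlled boron aldol). No ring is closed. The relative configuration of C2 and C3 is fixed by the enolate geometry and the chair, while the absolute configuration comes from the isopinocampheyl ligands, which should expose the re face of the aldehyde and so give 3S and with it 2R. The step needs high (Z) selectivity, secured by the triflate/iPr2NEt pair and by the aryl group, which avoids a cis relationship to the methyl, and it needs aldehyde face selectivity, which rests on the ligands alone; because acetaldehyde is small, the enantiomeric purity should be raised by crystallising diol 6.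

Step 2
Reactants: 5 (2R,3S)-3-hydroxy-2-methyl-1-(3,4,5-trimethoxyphenyl)butan-1-one
Product: 6 (1R,2R,3S)-2-methyl-1-(3,4,5-trimethoxyphenyl)butane-1,3-diol
Conditions: Me4NBH(OAc)3 (6 equiv), MeCN/AcOH 1:1, −30 → 0 °C; aq. sodium potassium tartrate; recrystallisation
Reagents that add atoms: none
Why: Evans–Saksena hydroxyl-directed reduction: the C3 hydroxyl displaces an acetate on boron and the tethered hydride is delivered to the acid-activated C1 ketone inside a six-membered chair, with the C3 methyl equatorial and the carbonyl substituent turned away from the axial acetoxy group, so the new C1 hydroxyl should be 1,3-anti to O3 (1R); without this tether the reagent is too weak to reduce the ketone.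

Step 3
Reactants: 6 (1R,2R,3S)-2-methyl-1-(3,4,5-trimethoxyphenyl)butane-1,3-diol
Product: 7 (1R,2S,3S)-3-[(tert-butyldimethylsilyl)oxy]-2-methyl-1-(3,4,5-trimethoxyphenyl)butan-1-ol
Conditions: TBSCl (1.05 equiv), imidazole (2.5 equiv), DMF, −20 → 0 °C
Reagents that add atoms: tert-butyldimethylsilyl chloride, CC(C)(C)[Si](C)(C)Cl
Why: Selective silyl ether formation under steric control: the C3 methyl carbinol is less encumbered than the benzylic C1 hydroxyl, which is flanked by ring A and the C2 branch, so one equivalent of the bulky silyl chloride at low temperature should take O3; no stereocentre is touched (the C2 descriptor changes from R to S through the priority rules only).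

Step 4
Reactants: 7 (1R,2S,3S)-3-[(tert-butyldimethylsilyl)oxy]-2-methyl-1-(3,4,5-trimethoxyphenyl)butan-1-ol; 8 3,4-dimethoxybenzoyl chloride
Product: 9 (1R,2S,3S)-3-[(tert-butyldimethylsilyl)oxy]-2-methyl-1-(3,4,5-trimethoxyphenyl)butyl 3,4-dimethoxybenzoate
Conditions: 8 (1.5 equiv), Et3N (3 equiv), 4-(dimethylamino)pyridine (0.3 equiv), CH2Cl2, 0 °C → rt
Reagents that add atoms: none
Why: Acylation of an alcohol by an acid chloride under nucleophilic catalysis (N-acylpyridinium intermediate): only O1 is free, the C1–O bond is not broken so C1 keeps its configuration, and the silyl ether tolerates the amine bases.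

Step 5
Reactants: 9 (1R,2S,3S)-3-[(tert-butyldimethylsilyl)oxy]-2-methyl-1-(3,4,5-trimethoxyphenyl)butyl 3,4-dimethoxybenzoate
Product: 10 (1R,2R,3S)-3-hydroxy-2-methyl-1-(3,4,5-trimethoxyphenyl)butyl 3,4-dimethoxybenzoate (CNP0167175.1)
Conditions: HF·pyridine, pyridine, THF, 0 °C → rt; aq. NaHCO3
Reagents that add atoms: none
Why: Fluoride-mediated desilylation driven by the strong Si–F bond; the buffered, weakly acidic medium never generates a free C3 alkoxide, so 1,3 O-to-O migration of the aroyl group from O1 to O3 should be suppressed, and it is too mild to ionise the benzylic ester.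

**Compound list**

1 | 1-(3,4,5-trimethoxyphenyl)propan-1-one | CCC(=O)c1cc(OC)c(OC)c(OC)c1 | starting material
2 | acetaldehyde | CC=O | starting material
3 | (Z)-1-(3,4,5-trimethoxyphenyl)prop-1-en-1-yl diisopinocampheylborinate, isopinocampheyl groups from (−)-α-pinene | C/C=C(\OB([C@H]1C[C@H]2C[C@@H]([C@@H]1C)C2(C)C)[C@H]1C[C@H]2C[C@@H]([C@@H]1C)C2(C)C)c1cc(OC)c(OC)c(OC)c1 | intermediate
4 | O3-diisopinocampheylboryl derivative of 5 (boron aldolate, 2R,3S) | COc1cc(cc(OC)c1OC)C(=O)[C@H](C)[C@H](C)OB([C@H]1C[C@H]2C[C@@H]([C@@H]1C)C2(C)C)[C@H]1C[C@H]2C[C@@H]([C@@H]1C)C2(C)C | intermediate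
5 | (2R,3S)-3-hydroxy-2-methyl-1-(3,4,5-trimethoxyphenyl)butan-1-one | COc1cc(cc(OC)c1OC)C(=O)[C@H](C)[C@H](C)O | intermediate
6 | (1R,2R,3S)-2-methyl-1-(3,4,5-trimethoxyphenyl)butane-1,3-diol | O[C@@H](c1cc(OC)c(OC)c(OC)c1)[C@H](C)[C@H](C)O | intermediate
7 | (1R,2S,3S)-3-[(tert-butyldimethylsilyl)oxy]-2-methyl-1-(3,4,5-trimethoxyphenyl)butan-1-ol | O[C@@H](c1cc(OC)c(OC)c(OC)c1)[C@H](C)[C@H](C)O[Si](C)(C)C(C)(C)C | intermediate
8 | 3,4-dimethoxybenzoyl chloride | COc1ccc(C(=O)Cl)cc1OC | starting material
9 | (1R,2S,3S)-3-[(tert-butyldimethylsilyl)oxy]-2-methyl-1-(3,4,5-trimethoxyphenyl)butyl 3,4-dimethoxybenzoate | COc1ccc(C(=O)O[C@@H](c2cc(OC)c(OC)c(OC)c2)[C@H](C)[C@H](C)O[Si](C)(C)C(C)(C)C)cc1OC | intermediate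
10 | (1R,2R,3S)-3-hydroxy-2-methyl-1-(3,4,5-trimethoxyphenyl)butyl 3,4-dimethoxybenzoate | COc1ccc(C(=O)O[C@@H](c2cc(OC)c(OC)c(OC)c2)[C@H](C)[C@H](C)O)cc1OC | target

Total step count: 5. Longest linear sequence: 5 steps.

**Steps most likely to fail**

Step 1. The boron ligands may discriminate the two faces of the small aldehyde only partly, and volatile acetaldehyde may be lost or self-condense before it is captured. The fallback is auxiliary control; it sets out from compound 2 and comes back at compound 5. An Evans syn aldol of commercial (R)-4-benzyl-3-propanoyl-1,3-oxazolidin-2-one F1 with 2 (Bu2BOTf, iPr2NEt, CH2Cl2, −78 → 0 °C; H2O2 work-up) should give (R)-4-benzyl-3-[(2R,3S)-3-hydroxy-2-methylbutanoyl]-1,3-oxazolidin-2-one F2, both centres being set by the auxiliary. Transamidation (MeONHMe·HCl, AlMe3, CH2Cl2, −15 → 0 °C) would give the Weinreb amide (2R,3S)-3-hydroxy-N-methoxy-N,2-dimethylbutanamide F3. Commercial 3,4,5-trimethoxyphenylmagnesium bromide F4 (2.5 equiv, THF, −20 → 0 °C, the first equivalent being spent on the hydroxyl) would then convert F3 into 5 by the Weinreb ketone synthesis.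

Step 3. The silyl chloride may not distinguish the two secondary hydroxyls well enough, so that O1 or both oxygens are silylated. The fallback protects before the second hydroxyl exists; it sets out from compound 5 and comes back at compound 7. Silylation of the single hydroxyl of 5 (TBSCl, imidazole, DMF, rt) would give (2R,3S)-3-[(tert-butyldimethylsilyl)oxy]-2-methyl-1-(3,4,5-trimethoxyphenyl)butan-1-one F5. Reduction with LiBH(s-Bu)3 (THF, −78 °C) under Felkin–Anh control, the hydride approaching anti to the silyloxy-bearing C3 substituent and past the C2 hydrogen, should give the 1,2-anti alcohol 7, with chromatographic removal of any C1 epimer.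

Step 2. Hydride delivery to the electron-rich, conjugated aryl ketone may be sluggish and the 1,3-anti preference incomplete. The fallback is an Evans–Tishchenko reduction; it sets out from compound 5 and comes back at compound 6. With benzaldehyde (4 equiv) and SmI2 (0.2 equiv) in THF at −10 °C, the samarium-bound hemiacetal formed at O3 should pass its hydride intramolecularly to C1 and give the anti monoester (2S,3S,4R)-4-hydroxy-3-methyl-4-(3,4,5-trimethoxyphenyl)butan-2-yl benzoate F6; methanolysis (K2CO3, MeOH, rt) would then give 6.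

**Further compounds**

F1 | step 1 | (R)-4-benzyl-3-propanoyl-1,3-oxazolidin-2-one | CCC(=O)N1[C@H](Cc2ccccc2)COC1=O
F2 | step 1 | (R)-4-benzyl-3-[(2R,3S)-3-hydroxy-2-methylbutanoyl]-1,3-oxazolidin-2-one | O=C1OC[C@@H](Cc2ccccc2)N1C(=O)[C@H](C)[C@H](C)O
F3 | step 1 | (2R,3S)-3-hydroxy-N-methoxy-N,2-dimethylbutanamide | CON(C)C(=O)[C@H](C)[C@H](C)O
F4 | step 1 | 3,4,5-trimethoxyphenylmagnesium bromide | COc1cc([Mg]Br)cc(OC)c1OC
F5 | step 3 | (2R,3S)-3-[(tert-butyldimethylsilyl)oxy]-2-methyl-1-(3,4,5-trimethoxyphenyl)butan-1-one | COc1cc(cc(OC)c1OC)C(=O)[C@H](C)[C@H](C)O[Si](C)(C)C(C)(C)C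
F6 | step 2 | (2S,3S,4R)-4-hydroxy-3-methyl-4-(3,4,5-trimethoxyphenyl)butan-2-yl benzoate | O[C@@H](c1cc(OC)c(OC)c(OC)c1)[C@H](C)[C@H](C)OC(=O)c1ccccc1
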